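**Retrosynthetic overview**

- The target, a depside with no stereocentre, is cut at the aryl ester C–O bond into a ring A acid (2-benzyloxy-4-methoxy-6-pentylbenzoic acid) and a ring B phenol (benzyl 2,4-dihydroxy-6-propylbenzoate). The C2′ methyl ether is added after the coupling, and both benzyl groups are removed last.
- The strategy rests on the substitution pattern of ring A: C1 (carboxyl) is flanked by C2–O and C6–pentyl and faces C4–OMe across the ring. C1, C2, C3 and C6 map onto C5, C4, C3 and C6 of a 4-alkoxy-6-pentyl-2-pyrone-5-carboxylate; C4 (with its OMe) and C5 come from 1,1-dimethoxyethene.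
- Ring A is therefore made by [4+2] addition of the ketene acetal across pyrone C3/C6, followed by loss of CO2 and methanol. The C2 oxygen (benzyl) and the C4 oxygen (methyl) come from different partners and are differentiated from the outset.
- The pyrone comes from dimethyl 3-oxopentanedioate by C-acylation with hexanoyl chloride, enol-lactonisation and O-benzylation.
- Order of ring formation: pyranone ring (step 2), then ring A (step 4); ring B is bought as the preformed arene.

Key step: step 4

Assumption: 2,4-dihydroxy-6-propylbenzoic acid and 1,1-dimethoxyethene are taken as purchasable compounds.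

**Route**

Step 1
Reactants: 1 dimethyl 3-oxopentanedioate; 2 hexanoyl chloride
Product: 3 dimethyl 2-hexanoyl-3-oxopentanedioate
Conditions: MgCl2 (1 equiv), pyridine (2 equiv), 2 (1.0 equiv), CH2Cl2, 0 °C to rt; aq. HCl work-up
Reagents that add atoms: none
Why: Magnesium chelation of the β-keto ester allows soft enolisation by pyridine and directs the acid chloride to carbon (Claisen-type C-acylation under MgCl2/amine conditions), and the chelated tricarbonyl product is protected from a second acylation.

Step 2
Reactants: 3 dimethyl 2-hexanoyl-3-oxopentanedioate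
Product: 4 methyl 4-hydroxy-2-oxo-6-pentyl-2H-pyran-5-carboxylate
Conditions: conc. H2SO4, 0 °C to rt, then ice-water
Reagents that add atoms: none
Why: In this acid-promoted enol-lactonisation the enol oxygen of the hexanoyl ketone attacks the distal CH2CO2Me ester in a 6-exo-trig acyl substitution with loss of methanol, while the ester on the acylated carbon cannot reach a six-membered lactone and remains as the C5 ester of the 4-hydroxy-2-pyrone.

Step 3
Reactants: 4 methyl 4-hydroxy-2-oxo-6-pentyl-2H-pyran-5-carboxylate; 5 benzyl bromide
Product: 6 methyl 4-(benzyloxy)-2-oxo-6-pentyl-2H-pyran-5-carboxylate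
Conditions: K2CO3, DMF, rt to 50 °C
Reagents that add atoms: none
Why: Williamson-type O-alkylation of the acidic vinylogous-acid hydroxyl as its potassium salt in a dipolar aprotic solvent should take place at the C4 oxygen, the usual outcome for 4-hydroxy-2-pyrones with benzylic halides.

Step 4
Reactants: 6 methyl 4-(benzyloxy)-2-oxo-6-pentyl-2H-pyran-5-carboxylate; 7 1,1-dimethoxyethene
Product: 10 methyl 2-(benzyloxy)-4-methoxy-6-pentylbenzoate, via oxabicyclooctenone adduct 8 (not isolated), via dimethoxycyclohexadiene 9 (not isolated)
Conditions: 7 (5 equiv), toluene, base-washed sealed tube, 130–150 °C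
Reagents that add atoms: none
Why: The nucleophilic CH2 terminus of the ketene acetal attacks pyrone C6 (β to the C5 ester and vinylogous to the lactone carbonyl) while the dimethoxy carbon bonds to C3, in an asynchronous inverse-electron-demand Diels–Alder reaction of the 2-pyrone as electron-poor diene; the closest known case is the conversion of alkyl coumalates (2-pyrone-5-carboxylates) with ketene acetals into 4-alkoxybenzoates. Ring A closes as a six-membered carbocycle in this intermolecular [4+2] mode to give the 2-oxabicyclo[2.2.2]octenone 8, whose lactone bridge leaves as CO2 in a retro-[4+2] step to give diene 9. Loss of one methanol across the C(OMe)2–CH2 unit of 9 then aromatises the ring, so the two bridgehead stereocentres of 8 are transient and the product has none. The selectivity required is regiochemical: the methoxy carbon must end para to the ester, which is secured because the polarisation of the pyrone (C6 electrophilic through the C5 ester, C3 the enolate-like terminus) matches that of the ketene acetal (CH2 nucleophilic, acetal carbon cation-stabilising). The C4 benzyloxy group donates into the diene and lowers its reactivity, so an excess of 7 and a sealed tube at 130–150 °C are specified; the benzyl ether and both esters tolerate these neutral thermal conditions.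

Step 5
Reactants: 10 methyl 2-(benzyloxy)-4-methoxy-6-pentylbenzoate
Product: 11 2-(benzyloxy)-4-methoxy-6-pentylbenzoic acid
Conditions: KOH, DMSO–H2O (4:1), 90–100 °C; then aq. HCl to pH 2
Reagents that add atoms: potassium hydroxide, [K+].[OH-]
Why: Saponification with poorly solvated hydroxide in aqueous DMSO is the standard way to cleave 2,6-disubstituted methyl benzoates, and the benzyl and methyl aryl ethers are inert to it.

Step 6
Reactants: 12 2,4-dihydroxy-6-propylbenzoic acid; 5 benzyl bromide
Product: 13 benzyl 2,4-dihydroxy-6-propylbenzoate
Conditions: KHCO3, DMF, rt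
Reagents that add atoms: none
Why: Hydrogen carbonate deprotonates only the carboxylic acid, so SN2 alkylation of the carboxylate gives the benzyl ester with both phenols untouched, and room temperature avoids decarboxylation of the β-resorcylic acid.

Step 7
Reactants: 11 2-(benzyloxy)-4-methoxy-6-pentylbenzoic acid; 13 benzyl 2,4-dihydroxy-6-propylbenzoate
Product: 15 benzyl 4-{[2-(benzyloxy)-4-methoxy-6-pentylbenzoyl]oxy}-2-hydroxy-6-propylbenzoate, via mixed trifluoroacetic anhydride 14 (not isolated)
Conditions: (CF3CO)2O, toluene, rt
Reagents that add atoms: none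
Why: In this mixed-anhydride esterification the electron-rich hindered aroyl group is transferred as an acylium-like species to the free C4 hydroxyl of 13, whereas the C2 hydroxyl is held in a hydrogen bond to the ester carbonyl and stays unacylated, as is usual in depside couplings.

Step 8
Reactants: 15 benzyl 4-{[2-(benzyloxy)-4-methoxy-6-pentylbenzoyl]oxy}-2-hydroxy-6-propylbenzoate
Product: 16 benzyl 4-{[2-(benzyloxy)-4-methoxy-6-pentylbenzoyl]oxy}-2-methoxy-6-propylbenzoate
Conditions: MeI, K2CO3, dry DMF, rt
Reagents that add atoms: iodomethane, CI
Why: Williamson methylation of the only free phenol should proceed under anhydrous carbonate conditions, while the depside ester is shielded from attack by the two ortho substituents of the ring A aroyl group.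

Step 9
Reactants: 16 benzyl 4-{[2-(benzyloxy)-4-methoxy-6-pentylbenzoyl]oxy}-2-methoxy-6-propylbenzoate
Product: 17 4-[(2-hydroxy-4-methoxy-6-pentylbenzoyl)oxy]-2-methoxy-6-propylbenzoic acid
Conditions: H2 (1 atm), 10% Pd/C, EtOAc, rt
Reagents that add atoms: none
Why: Catalytic hydrogenolysis removes the benzyl ether and the benzyl ester in one neutral operation, which leaves the base- and acid-sensitive depside ester and both methyl ethers intact.

**Compound list**

1 | dimethyl 3-oxopentanedioate | COC(=O)CC(=O)CC(=O)OC | starting material
2 | hexanoyl chloride | CCCCCC(=O)Cl | starting material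
3 | dimethyl 2-hexanoyl-3-oxopentanedioate (racemic, largely enolised) | CCCCCC(=O)C(C(=O)OC)C(=O)CC(=O)OC | intermediate
4 | methyl 4-hydroxy-2-oxo-6-pentyl-2H-pyran-5-carboxylate | CCCCCC1=C(C(=O)OC)C(O)=CC(=O)O1 | intermediate
5 | benzyl bromide | BrCc1ccccc1 | starting material
6 | methyl 4-(benzyloxy)-2-oxo-6-pentyl-2H-pyran-5-carboxylate | CCCCCC1=C(C(=O)OC)C(OCc2ccccc2)=CC(=O)O1 | intermediate
7 | 1,1-dimethoxyethene | C=C(OC)OC | starting material
8 | methyl 5-(benzyloxy)-8,8-dimethoxy-3-oxo-1-pentyl-2-oxabicyclo[2.2.2]oct-5-ene-6-carboxylate (racemic) | O=C1OC2(CCCCC)CC(OC)(OC)C1C(OCc1ccccc1)=C2C(=O)OC | intermediate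
9 | methyl 6-(benzyloxy)-4,4-dimethoxy-2-pentylcyclohexa-1,5-diene-1-carboxylate | CCCCCC1=C(C(=O)OC)C(OCc2ccccc2)=CC(OC)(OC)C1 | intermediate
10 | methyl 2-(benzyloxy)-4-methoxy-6-pentylbenzoate | CCCCCc1cc(OC)cc(OCc2ccccc2)c1C(=O)OC | intermediate
11 | 2-(benzyloxy)-4-methoxy-6-pentylbenzoic acid | CCCCCc1cc(OC)cc(OCc2ccccc2)c1C(=O)O | intermediate
12 | 2,4-dihydroxy-6-propylbenzoic acid | CCCc1cc(O)cc(O)c1C(=O)O | starting material
13 | benzyl 2,4-dihydroxy-6-propylbenzoate | CCCc1cc(O)cc(O)c1C(=O)OCc1ccccc1 | intermediate
14 | 2-(benzyloxy)-4-methoxy-6-pentylbenzoic trifluoroacetic anhydride | CCCCCc1cc(OC)cc(OCc2ccccc2)c1C(=O)OC(=O)C(F)(F)F | intermediate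
15 | benzyl 4-{[2-(benzyloxy)-4-methoxy-6-pentylbenzoyl]oxy}-2-hydroxy-6-propylbenzoate | CCCCCc1cc(OC)cc(OCc2ccccc2)c1C(=O)Oc1cc(CCC)c(C(=O)OCc2ccccc2)c(O)c1 | intermediate
16 | benzyl 4-{[2-(benzyloxy)-4-methoxy-6-pentylbenzoyl]oxy}-2-methoxy-6-propylbenzoate | CCCCCc1cc(OC)cc(OCc2ccccc2)c1C(=O)Oc1cc(CCC)c(C(=O)OCc2ccccc2)c(OC)c1 | intermediate
17 | 4-[(2-hydroxy-4-methoxy-6-pentylbenzoyl)oxy]-2-methoxy-6-propylbenzoic acid | CCCCCc1cc(OC)cc(O)c1C(=O)Oc1cc(CCC)c(C(=O)O)c(OC)c1 | target

**Summary**

Total step count: 9. Longest linear sequence: 8 (steps 1, 2, 3, 4, 5, 7, 8, 9).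

**Steps most likely to fail**

1. Step 4. The benzyloxy donor at pyrone C4 may lower the diene reactivity so far that cycloaddition does not compete with thermal oligomerisation of the ketene acetal, or the acetal may add at C4 with displacement of the benzyloxy group instead of engaging C6 and C3. The fallback gives up the ring construction and sets the ring A pattern on a preformed arene. It sets out from benzyl bromide 5 together with purchased methyl 2,4-dihydroxy-6-pentylbenzoate F1. The free para hydroxyl of F1 is methylated selectively (MeI, 1.05 equiv, K2CO3, acetone, rt), the C2 hydroxyl being held back by its hydrogen bond to the ester, to give methyl 2-hydroxy-4-methoxy-6-pentylbenzoate F2. Benzylation of the chelated hydroxyl of F2 with 5 (K2CO3, DMF, 60 °C) then gives compound 10, where the route is rejoined.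

2. Step 3. The ambident pyronate may be benzylated at C3 or through the lactone carbonyl oxygen (giving a 2-benzyloxy-4-pyranone) rather than at the C4 oxygen. The fallback replaces alkylation of the anion by a halide with activation of the alcohol: Mitsunobu etherification of 4 with benzyl alcohol (PPh3, diisopropyl azodicarboxylate, THF, 0 °C to rt). Under these neutral conditions the alkoxyphosphonium ion is attacked by the C4 oxygen, a mode established for 4-hydroxy-2-pyrones. It sets out from compound 4, returns at compound 6 and passes through no new compound.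

3. Step 8. Under carbonate the ring B phenoxide may cleave or transfer the ring A aroyl group between molecules, or the hydrogen-bonded hydroxyl may be methylated incompletely. The fallback places the methyl ether before the coupling and sets out from compound 13:
   - Selective allylation of the free C4 hydroxyl (allyl bromide, 1.05 equiv, K2CO3, acetone, rt) gives benzyl 2-hydroxy-4-(prop-2-en-1-yloxy)-6-propylbenzoate F3.
   - Methylation of the chelated hydroxyl (MeI, K2CO3, DMF, 50 °C) gives benzyl 2-methoxy-4-(prop-2-en-1-yloxy)-6-propylbenzoate F4.
   - Allyl transfer to morpholine (Pd(PPh3)4 cat., a zerovalent palladium complex, THF, rt) frees benzyl 4-hydroxy-2-methoxy-6-propylbenzoate F5 without touching the benzyl ester.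
   - Coupling of F5 with acid 11 under the conditions of step 7 ((CF3CO)2O, toluene, rt, through mixed anhydride 14) gives compound 16, where the route is rejoined.

**Further compounds**

F1 | step 4 | methyl 2,4-dihydroxy-6-pentylbenzoate | CCCCCc1cc(O)cc(O)c1C(=O)OC
F2 | step 4 | methyl 2-hydroxy-4-methoxy-6-pentylbenzoate | CCCCCc1cc(OC)cc(O)c1C(=O)OC
F0 | step 3 | none | none
F3 | step 8 | benzyl 2-hydroxy-4-(prop-2-en-1-yloxy)-6-propylbenzoate | CCCc1cc(OCC=C)cc(O)c1C(=O)OCc1ccccc1
F4 | step 8 | benzyl 2-methoxy-4-(prop-2-en-1-yloxy)-6-propylbenzoate | CCCc1cc(OCC=C)cc(OC)c1C(=O)OCc1ccccc1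
F5 | step 8 | benzyl 4-hydroxy-2-methoxy-6-propylbenzoate | CCCc1cc(O)cc(OC)c1C(=O)OCc1ccccc1
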